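**Strategy**
Cuts: first the two aryl–C(=O) bonds to the 2,4-dihydroxyphenyl rings (acyl carbons traced to two Weinreb amides, both rings to one aryl–metal reagent), then the C5–vinyl bond (Heck), then the C3–C3a bond of the dihydrofuran by retro ring contraction to a (2S)-2-arylchroman-4-one, last the C2–aryl bond (conjugate addition to 6-bromochromone).
Enabling feature: in the dihydrofuran ring, C3 carries the benzo carbon C3a and an exocyclic carbonyl carbon beside an unchanged O1–C2(H)(4-hydroxyphenyl) unit. This is the imprint of a flavanone whose C4a has moved from C4 to C3 while C4 is pushed out of the ring at the carboxyl oxidation level.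
Forward order: the benzopyranone ring is bought, C2 is arylated, the pyranone contracts to the dihydrofuran, the C5 side chain is attached, both resorcinol ketone rings are added in one operation, and five MOM ethers are removed at the end.
Stereochemistry: C2 (S) comes from a ligand-controlled asymmetric conjugate addition. C3 (S) is relayed from C2 in the contraction (oxidant anti to the C2 aryl, shift with inversion, giving the 2,3-trans ester, which is also the thermodynamic isomer). The E alkene comes from the Heck reaction.

Key step: step 3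

Assumption: in step 2 the (R)-antipode of the t-BuPyOx ligand is taken to deliver the aryl group to the chromone face that gives the 2S flavanone, by analogy with the facial preference of this catalyst on cyclic enones; if the sense proves opposite, the (S)-ligand is used.

Step 1
Reactants: 1 4-hydroxyphenylboronic acid
Product: 2 4-(pivaloyloxy)phenylboronic acid
Conditions: PivCl, pyridine, THF, 0 °C to rt; dilute aq. HCl work-up
Reagents that add atoms: pivaloyl chloride, CC(C)(C)C(Cl)=O
Why: O-acylation of the phenol with an acid chloride under amine base, in which any boron–acyl mixed anhydride is hydrolysed back to the free boronic acid on aqueous work-up; the hindered, electron-withdrawing pivalate is chosen because it later deactivates ring B in the ring contraction.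

Step 2
Reactants: 3 6-bromochromone; 2 4-(pivaloyloxy)phenylboronic acid
Product: 4 (S)-6-bromo-2-[4-(pivaloyloxy)phenyl]chroman-4-one
Conditions: Pd(OCOCF3)2 (5 mol%), (R)-t-BuPyOx (6 mol%), NH4PF6 (30 mol%), H2O (5 equiv), ClCH2CH2Cl, 60 °C
Reagents that add atoms: none
Why: Catalytic asymmetric conjugate addition of an arylboronic acid to a chromone under cationic divalent palladium with a pyridine-oxazoline ligand, a known route to enantioenriched 2-arylchromanones that leaves the aryl bromide alone because no zerovalent palladium is formed; the C2 stereocentre is set by the ligand, which fixes the enone face onto which the aryl–palladium species inserts.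

Step 3
Reactants: 4 (S)-6-bromo-2-[4-(pivaloyloxy)phenyl]chroman-4-one
Product: 7 methyl (2S,3S)-5-bromo-2-[4-(pivaloyloxy)phenyl]-2,3-dihydrobenzofuran-3-carboxylate, via enol ether 5 (not isolated), via iodanyl ketal 6 (not isolated)
Conditions: HC(OMe)3, conc. H2SO4 (cat.), rt, then PhI(OAc)2, 0 °C to rt; aq. NaHCO3 work-up
Reagents that add atoms: trimethyl orthoformate, COC(OC)OC
Why: In acidic orthoformate the ketone becomes enol ether 5, electrophilic trivalent iodine adds to C3 on the face away from the C2 aryl group and methanol caps C4 to give ketal 6, whose equatorial C3–I bond lies anti-periplanar to the C4–C4a ring bond, so C4a shifts from C4 to C3 as iodobenzene leaves (a semipinacol-type 1,2-aryl shift through a phenonium-like transition state) and the dimethoxycarbenium ion left at C4 is hydrolysed to the methyl ester. The closest known reaction is the hypervalent-iodine oxidative ring contraction of flavanones to methyl trans-2-aryl-2,3-dihydrobenzofuran-3-carboxylates, applied here to an enantioenriched 6-bromo-4'-acyloxy member of the same class. The five-membered dihydrofuran ring is closed by ring contraction and not by cyclization: the C3–C4a bond forms as the C4–C4a bond breaks, and C4 leaves the ring as the exocyclic ester carbon. C2 is a spectator and stays S, while C3 is set relative to it, because iodine enters anti to the C2 aryl and the shift inverts C3, placing the ester trans to the aryl group (2S,3S), which is also the preferred arrangement at this epimerizable centre. The step needs migration of ring A instead of ring B (which would lead to an isoflavone), no dehydrogenation to the flavone and no ionization of the C2–O bond; the ketal oxygens and the ring oxygen ortho to C4a raise the migratory aptitude of ring A, the pivaloyloxy group deactivates ring B toward migration and benzylic ionization, and the bromide (meta to C4a) is inert.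

Step 4
Reactants: 7 methyl (2S,3S)-5-bromo-2-[4-(pivaloyloxy)phenyl]-2,3-dihydrobenzofuran-3-carboxylate; 8 N-methoxy-N-methylacrylamide
Product: 9 methyl (2S,3S)-5-[(E)-3-[methoxy(methyl)amino]-3-oxoprop-1-en-1-yl]-2-[4-(pivaloyloxy)phenyl]-2,3-dihydrobenzofuran-3-carboxylate
Conditions: Pd(OAc)2 (5 mol%), P(o-tol)3 (10 mol%), Et3N, DMF, 100 °C
Reagents that add atoms: none
Why: Mizoroki–Heck reaction of the aryl bromide with the acrylamide (oxidative addition to zerovalent palladium, syn insertion, syn β-hydride elimination) should give the E-cinnamoyl Weinreb amide, and the amine base is too weak to harm the aryl pivalate or to move the ester away from its favoured trans position.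

Step 5
Reactants: 9 methyl (2S,3S)-5-[(E)-3-[methoxy(methyl)amino]-3-oxoprop-1-en-1-yl]-2-[4-(pivaloyloxy)phenyl]-2,3-dihydrobenzofuran-3-carboxylate
Product: 10 (2S,3S)-2-(4-hydroxyphenyl)-N-methoxy-5-[(E)-3-[methoxy(methyl)amino]-3-oxoprop-1-en-1-yl]-N-methyl-2,3-dihydrobenzofuran-3-carboxamide
Conditions: AlMe3, MeNH(OMe)·HCl (excess of each), CH2Cl2, 0 °C to 40 °C; cold 1 M aq. HCl work-up
Reagents that add atoms: N,O-dimethylhydroxylamine hydrochloride, CNOC.Cl
Why: Weinreb aminolysis with the aluminium amide made from AlMe3 and the amine hydrochloride should convert the hindered methyl ester into the N-methoxy-N-methylamide and, used in excess, also transfer the pivaloyl group to the amine, so the phenol is unmasked in the same operation while the cinnamoyl Weinreb amide is unaffected.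

Step 6
Reactants: 10 (2S,3S)-2-(4-hydroxyphenyl)-N-methoxy-5-[(E)-3-[methoxy(methyl)amino]-3-oxoprop-1-en-1-yl]-N-methyl-2,3-dihydrobenzofuran-3-carboxamide
Product: 11 (2S,3S)-N-methoxy-5-[(E)-3-[methoxy(methyl)amino]-3-oxoprop-1-en-1-yl]-2-[4-(methoxymethoxy)phenyl]-N-methyl-2,3-dihydrobenzofuran-3-carboxamide
Conditions: MOMCl, iPr2NEt, CH2Cl2, 0 °C to rt
Reagents that add atoms: chloromethyl methyl ether, COCCl
Why: O-alkylation of the phenol with chloromethyl methyl ether under amine base (methoxymethyl ether formation) installs an acetal that tolerates aryl–metal reagents and falls later together with the other four.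

Step 7
Reactants: 12 4-bromoresorcinol
Product: 13 1-bromo-2,4-bis(methoxymethoxy)benzene
Conditions: MOMCl, iPr2NEt, CH2Cl2, 0 °C to rt
Reagents that add atoms: chloromethyl methyl ether, COCCl
Why: Twofold methoxymethyl ether formation on both phenols under the same amine-base conditions; the ortho acetal oxygen will later chelate and stabilize the aryl–metal species.

Step 8
Reactants: 11 (2S,3S)-N-methoxy-5-[(E)-3-[methoxy(methyl)amino]-3-oxoprop-1-en-1-yl]-2-[4-(methoxymethoxy)phenyl]-N-methyl-2,3-dihydrobenzofuran-3-carboxamide; 13 1-bromo-2,4-bis(methoxymethoxy)benzene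
Product: 16 (E)-1-[2,4-bis(methoxymethoxy)phenyl]-3-[(2S,3S)-3-[2,4-bis(methoxymethoxy)benzoyl]-2-[4-(methoxymethoxy)phenyl]-2,3-dihydrobenzofuran-5-yl]prop-2-en-1-one, via aryllithium 14 (not isolated), via arylcerium dichloride 15 (not isolated)
Conditions: 13 (3 equiv), n-BuLi, THF, −78 °C; anhydrous CeCl3, THF, −78 °C; then 11, −78 to −20 °C; aq. NH4Cl
Reagents that add atoms: none
Why: Bromine–lithium exchange, transmetalation to the less basic arylcerium dichloride and twofold Weinreb ketone synthesis, in which each amide takes up one aryl group and rests as the chelated tetrahedral adduct until work-up, the cerium reagent favours 1,2-addition at the cinnamoyl amide and suppresses deprotonation at C3, and any C3 anion that does form should be reprotonated to the trans isomer because opening of the dihydrofuran from it (reverse 5-endo closure) is stereoelectronically poor.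

Step 9
Reactants: 16 (E)-1-[2,4-bis(methoxymethoxy)phenyl]-3-[(2S,3S)-3-[2,4-bis(methoxymethoxy)benzoyl]-2-[4-(methoxymethoxy)phenyl]-2,3-dihydrobenzofuran-5-yl]prop-2-en-1-one
Product: 17 (E)-3-[(2S,3S)-3-(2,4-dihydroxybenzoyl)-2-(4-hydroxyphenyl)-2,3-dihydrobenzofuran-5-yl]-1-(2,4-dihydroxyphenyl)prop-2-en-1-one (CNP0288976.2)
Conditions: 3 M aq. HCl, MeOH, 45 °C
Reagents that add atoms: none
Why: Acid-catalysed acetal exchange with methanol removes all five methoxymethyl groups as dimethoxymethane, the two ethers ortho to the carbonyl groups going first through hydrogen-bond assistance, and the mild temperature is meant to keep the 2'-hydroxychalcone from closing to a flavanone and the benzylic C2–O bond from ionizing.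

**Compound list**
1 | 4-hydroxyphenylboronic acid | OB(O)c1ccc(O)cc1 | starting material
2 | 4-(pivaloyloxy)phenylboronic acid | CC(C)(C)C(=O)Oc1ccc(B(O)O)cc1 | intermediate
3 | 6-bromochromone (6-bromo-4H-chromen-4-one) | O=c1ccoc2ccc(Br)cc12 | starting material
4 | (S)-6-bromo-2-[4-(pivaloyloxy)phenyl]chroman-4-one | O=C1C[C@@H](c2ccc(OC(=O)C(C)(C)C)cc2)Oc2ccc(Br)cc21 | intermediate
5 | enol ether, not isolated: (S)-6-bromo-4-methoxy-2-[4-(pivaloyloxy)phenyl]-2H-chromene | COC1=C[C@@H](c2ccc(OC(=O)C(C)(C)C)cc2)Oc2ccc(Br)cc21 | intermediate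
6 | iodanyl ketal, not isolated: 2,3-trans-3-[acetoxy(phenyl)iodanyl]-6-bromo-4,4-dimethoxy-2-[4-(pivaloyloxy)phenyl]chromane, C2 arranged as in 4 | COC1(OC)[C@H](I(OC(C)=O)c2ccccc2)[C@@H](c2ccc(OC(=O)C(C)(C)C)cc2)Oc2ccc(Br)cc21 | intermediate
7 | methyl (2S,3S)-5-bromo-2-[4-(pivaloyloxy)phenyl]-2,3-dihydrobenzofuran-3-carboxylate (2,3-trans) | Brc1ccc2c(c1)[C@H](C(=O)OC)[C@@H](c1ccc(OC(=O)C(C)(C)C)cc1)O2 | intermediate
8 | N-methoxy-N-methylacrylamide | C=CC(=O)N(C)OC | starting material
9 | methyl (2S,3S)-5-[(E)-3-[methoxy(methyl)amino]-3-oxoprop-1-en-1-yl]-2-[4-(pivaloyloxy)phenyl]-2,3-dihydrobenzofuran-3-carboxylate | CON(C)C(=O)/C=C/c1ccc2c(c1)[C@H](C(=O)OC)[C@@H](c1ccc(OC(=O)C(C)(C)C)cc1)O2 | intermediate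
10 | (2S,3S)-2-(4-hydroxyphenyl)-N-methoxy-5-[(E)-3-[methoxy(methyl)amino]-3-oxoprop-1-en-1-yl]-N-methyl-2,3-dihydrobenzofuran-3-carboxamide | CON(C)C(=O)/C=C/c1ccc2c(c1)[C@H](C(=O)N(C)OC)[C@@H](c1ccc(O)cc1)O2 | intermediate
11 | (2S,3S)-N-methoxy-5-[(E)-3-[methoxy(methyl)amino]-3-oxoprop-1-en-1-yl]-2-[4-(methoxymethoxy)phenyl]-N-methyl-2,3-dihydrobenzofuran-3-carboxamide | CON(C)C(=O)/C=C/c1ccc2c(c1)[C@H](C(=O)N(C)OC)[C@@H](c1ccc(OCOC)cc1)O2 | intermediate
12 | 4-bromoresorcinol (4-bromobenzene-1,3-diol) | Oc1ccc(Br)c(O)c1 | starting material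
13 | 1-bromo-2,4-bis(methoxymethoxy)benzene | COCOc1ccc(Br)c(OCOC)c1 | intermediate
14 | aryllithium, not isolated: 2,4-bis(methoxymethoxy)phenyllithium | [Li]c1ccc(OCOC)cc1OCOC | intermediate
15 | arylcerium dichloride, not isolated: dichloro[2,4-bis(methoxymethoxy)phenyl]cerium | Cl[Ce](Cl)c1ccc(OCOC)cc1OCOC | intermediate
16 | (E)-1-[2,4-bis(methoxymethoxy)phenyl]-3-[(2S,3S)-3-[2,4-bis(methoxymethoxy)benzoyl]-2-[4-(methoxymethoxy)phenyl]-2,3-dihydrobenzofuran-5-yl]prop-2-en-1-one | O=C(/C=C/c1ccc2c(c1)[C@H](C(=O)c1ccc(OCOC)cc1OCOC)[C@@H](c1ccc(OCOC)cc1)O2)c1ccc(OCOC)cc1OCOC | intermediate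
17 | (E)-3-[(2S,3S)-3-(2,4-dihydroxybenzoyl)-2-(4-hydroxyphenyl)-2,3-dihydrobenzofuran-5-yl]-1-(2,4-dihydroxyphenyl)prop-2-en-1-one (CNP0288976.2) | O=C(/C=C/c1ccc2c(c1)[C@H](C(=O)c1ccc(O)cc1O)[C@@H](c1ccc(O)cc1)O2)c1ccc(O)cc1O | target

**Count and risks**
Total steps: 9. Longest linear sequence: 8 steps (steps 1, 2, 3, 4, 5, 6, 8, 9, from 4-hydroxyphenylboronic acid 1).

Step 3 (ring contraction). What may go wrong: shift of ring B instead of ring A, dehydrogenation or simple α-methoxylation, or acid-mediated ring opening of the flavanone before the ketal has formed, which would erode the enantiomeric purity. Fallback, setting out from 4 and bringing about the same C4-to-C3 shift of C4a through a carbene instead of an iodonium species: kinetic enolization with LiN(SiMe3)2 in THF at −78 °C (kept cold so that the enolate does not expel the ring aryloxide) and trapping with CF3CO2CH2CF3 should give the 3-(trifluoroacetyl)flavanone F1. Detrifluoroacetylative diazo transfer (MsN3, Et3N, H2O, MeCN) would convert it into the 3-diazoflavanone F2, whose cyclic, s-Z-locked diazo ketone is the geometry that favours a concerted Wolff rearrangement. Irradiation in methanol (λ > 300 nm) should lead to the ring-contracted ketene F3, which adds methanol; protonation anti to the C2 aryl is expected to give mainly the cis ester F4. DBU in toluene would then epimerize C3 to the trans isomer, and the fallback comes back to the route at 7, with C2 untouched throughout.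

Step 8 (twofold aryl ketone formation). What may go wrong: deprotonation at C3 outrunning addition at the hindered amide, a stalled second addition, or conjugate addition at the cinnamoyl unit. Fallback, setting out from 11 and replacing acyl substitution by aldehyde addition and oxidation: i-Bu2AlH in THF at −78 °C should reduce both Weinreb amides to the dialdehyde F5. The arylcerium 15 (made from 13 as in the route) would add to both aldehydes at −78 °C, much faster than any α-deprotonation, to give the bis-carbinol F6 as a mixture of carbinol epimers. Dess–Martin periodinane (NaHCO3, CH2Cl2) would oxidize both secondary alcohols, and the fallback comes back to the route at 16.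

Step 5 (aminolysis with loss of the pivalate). What may go wrong: slow aminolysis at the hindered C3 ester, incomplete pivalate transfer, or Lewis-acid ionization of the C2–O bond once the electron-rich phenoxide is unmasked, with loss of configuration. Fallback, setting out from 9 and replacing direct aminolysis by hydrolysis and amide coupling: LiOH in THF/MeOH/H2O (0 °C to rt) should cleave the methyl ester and the pivalate to give the hydroxy acid F7. Coupling with MeNH(OMe)·HCl (EDC·HCl, HOBt, N-methylmorpholine, DMF) would form the C3 Weinreb amide, and the fallback comes back to the route at 10.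

**Further compounds**
F1 | step 3 | (2S)-6-bromo-2-[4-(pivaloyloxy)phenyl]-3-(trifluoroacetyl)chroman-4-one (C3 epimers and enol form) | O=C1C(C(=O)C(F)(F)F)[C@@H](c2ccc(OC(=O)C(C)(C)C)cc2)Oc2ccc(Br)cc21
F2 | step 3 | (R)-6-bromo-3-diazo-2-[4-(pivaloyloxy)phenyl]chroman-4-one (C2 arranged as in 4; the descriptor changes because C3 now outranks the aryl group) | O=C1C(=[N+]=[N-])[C@@H](c2ccc(OC(=O)C(C)(C)C)cc2)Oc2ccc(Br)cc21
F3 | step 3 | 5-bromo-3-(oxomethylidene)-2-[4-(pivaloyloxy)phenyl]-2,3-dihydrobenzofuran (ketene, C2 arranged as in 7) | O=C=C1[C@@H](c2ccc(OC(=O)C(C)(C)C)cc2)Oc2ccc(Br)cc21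
F4 | step 3 | methyl (2S,3R)-5-bromo-2-[4-(pivaloyloxy)phenyl]-2,3-dihydrobenzofuran-3-carboxylate (2,3-cis) | Brc1ccc2c(c1)[C@@H](C(=O)OC)[C@@H](c1ccc(OC(=O)C(C)(C)C)cc1)O2
F5 | step 8 | (2S,3S)-2-[4-(methoxymethoxy)phenyl]-5-[(E)-3-oxoprop-1-en-1-yl]-2,3-dihydrobenzofuran-3-carbaldehyde | O=C/C=C/c1ccc2c(c1)[C@H](C=O)[C@@H](c1ccc(OCOC)cc1)O2
F6 | step 8 | (E)-1-[2,4-bis(methoxymethoxy)phenyl]-3-[2,3-trans-3-{[2,4-bis(methoxymethoxy)phenyl](hydroxy)methyl}-2-[4-(methoxymethoxy)phenyl]-2,3-dihydrobenzofuran-5-yl]prop-2-en-1-ol (ring centres as in 11, carbinol centres mixed) | OC(/C=C/c1ccc2c(c1)[C@H](C(O)c1ccc(OCOC)cc1OCOC)[C@@H](c1ccc(OCOC)cc1)O2)c1ccc(OCOC)cc1OCOC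
F7 | step 5 | (2S,3S)-2-(4-hydroxyphenyl)-5-[(E)-3-[methoxy(methyl)amino]-3-oxoprop-1-en-1-yl]-2,3-dihydrobenzofuran-3-carboxylic acid | CON(C)C(=O)/C=C/c1ccc2c(c1)[C@H](C(=O)O)[C@@H](c1ccc(O)cc1)O2
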